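All runs were generated by integration from invented constants.

A one-step world is simple: a single first-order lag, whose end value equals the charge however fast the charge arrives. Here first and second end groups join to links, and the task was to rank four ways of bringing them together.

| flask | first end groups | second end groups | protic impurity | remark | time |
|---|---|---|---|---|---|
| maple | 0.25 M | 1 equiv | 0.075 M | run made earlier |  |
| oak | 0.25 M | 0.50 equiv | 0.075 M | run made earlier |  |
| birch | 0.25 M | 0.75 equiv | 0.075 M | run made earlier |  |
| alder | 0.25 M | 1 equiv | 0.15 M | run made earlier |  |
| teal | 0.25 M | 1.00 equiv | 0.0750 M | a single well-mixed tank run continuously and read at steady state, 2.0 min in it on average |  |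
| blue | 0.25 M | 1.00 equiv (fed, over 1.60 min) | 0.0750 M | a stirred flask in which second end groups is dosed at a steady rate over 1.60 min without added volume, worked up at 2.0 min | 2.0 min |
| green | 0.25 M | 1.00 equiv | 0.0750 M | a closed flask charged with all of it at once and left for 2.0 min | 2.0 min |
| ochre | 0.25 M (fed, over 1.60 min) | 1.00 equiv | 0.0750 M | a stirred flask in which first end groups is dosed at a steady rate over 1.60 min without added volume, worked up at 2.0 min | 2.0 min |

maple run (percent of the first end groups charged)

| time / s | links / % | first end groups / % |
|---|---|---|
| 10.0 | 21.1 | 74.7 |
| 20.0 | 27.2 | 74.2 |
| 50.0 | 32.6 | 67.4 |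
| 120 | 33.4 | 68.2 |

oak run (percent of the first end groups charged)

| time / min | links / % | first end groups / % |
|---|---|---|
| 0.667 | 12.5 | 86.6 |
| 1.33 | 12.7 | 85.8 |
| 2.00 | 14.4 | 85.9 |
| 2.50 | 14.7 | 87.4 |

birch run (percent of the first end groups charged)

| time / min | links / % | first end groups / % |
|---|---|---|
| 0.200 | 17.1 | 81.9 |
| 0.417 | 21.1 | 78.1 |
| 1.00 | 23.3 | 75.5 |
| 2.50 | 24.2 | 77.3 |

alder run (percent of the first end groups charged)

| time / min | links / % | first end groups / % |
|---|---|---|
| 0.333 | 17.8 | 82.5 |
| 0.833 | 21.7 | 80.1 |
| 1.50 | 21.1 | 80.8 |
| 2.50 | 20.4 | 82.1 |

(readings scatter by 1 percentage point)

* the set-up with the highest amount of links at the outlet or at the end, in percent of the first end groups put in ("none" if the first two lie within 2 percentage points) (teal / blue / green / ochre / none)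
* amount of links at the outlet or at the end, in percent of the first end groups put in, teal
* amount of links at the outlet or at the end, in percent of the first end groups put in, blue
* amount of links at the outlet or at the end, in percent of the first end groups put in, green
* amount of links at the outlet or at the end, in percent of the first end groups put in, ochre

- the stated concentrations are those of everything mixed, before any reaction; amounts are the same in each set-up
- the feed brings no volume worth counting
- the earlier runs were made in a closed, stirred flask

The closed runs were not that world: maple's last reading was 33.4% links from equal charges. I assumed that protic impurity takes one second end group each, and called what remains the surplus. Whatever surplus did not become links I called waste, using the last reading of each run: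

| Run | Surplus | Links | Waste |
|---|---|---|---|
| oak | 0.0500 M | 0.0367 M | 0.0133 M |
| alder | 0.100 M | 0.0510 M | 0.0490 M |
| birch | 0.113 M | 0.0605 M | 0.0520 M |
| maple | 0.175 M | 0.0835 M | 0.0915 M |

In powers of ten, from oak to maple, surplus rose 0.544 decades and waste 0.838, a slope of 1.54. A fixed split gives a slope of one, and this reading stands above it. So I took links as pseudo-first-order in c_second and the loss as growing with c_second squared. The ratio of loss to links is then c_second/cX, with cX a constant still to be found, and links receive the share cX/(cX + c_second).

For small surplus, waste is about surplus squared divided by 2 cX, so oak gave cX near 0.0943 M. In maple, the links still to come fell by half between the first two readings, which I read as a time constant τ = 14.6 s. Blue's feed times τ is 0.0380 M. Balancing feed against both paths put my estimate of c_second in blue at 0.0291 M, and my estimate of blue's links at 53.5%.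

The weak link was oak's small-surplus shortcut. Repeated substitution into the whole relation, links = cX ln(1 + surplus/cX), on maple brought the crossover concentration, the level at which links and loss run equally fast, to 0.0676 M. My estimate of blue's level became 0.0271 M and of blue's links 50.0%. I set green at maple's 33.4%, teal somewhat under blue, and ochre under green, since ochre's second end groups start above cX.

The forecast gave teal 28%, blue 32.5%, green 33%, ochre 9% and best none, holding that “dosing leaves selectivity unchanged”, whereas I put blue first.

The simulation gave teal 44.3%, blue 49.0%, green 32.5% and ochre 10.4%, so blue was the highest.

    first end groups + second end groups → links (k = 0.350 /M/s)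
    second end groups + protic impurity → quenched reagent (k = 7.10 /M/s)
    2 second end groups → self-condensation product (k = 0.580 /M/s)

After 1.00 min, blue held 8.82% of its second end groups, which is 0.0221 M, or 0.327 of cX. Ochre's second end groups peaked at 0.250 M, 3.70 times cX, and ochre ended with 10.4% links.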